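**Retrosynthetic overview** (spiro[5.5]undecane numbering: ring B = C1–C6, ring A = C6–C11, C6 = spiro carbon)

1. Target ⇐ ring A 3-methyl enone by α′-bromination, 1,2-reduction and dehydration (the C10 vinyl bromide and the 7,9-diene come last); C1–OH ⇐ C1 ketone.
2. Ring B ⇐ cleave C2–C3. The trans pair C3(Cl)(Me)–C4(H)Br next to C2H2–C1(=O) is the retron of an (E)-chloroalkene (C3=C4), opened by Br+ to an α-chlorocarbenium ion at C3, and of a 1-chloroethenyl group (C1=C2, a masked ketone), both carried by the quaternary spiro carbon C6 of a finished ring A.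
3. C6 ⇐ Pd-catalysed asymmetric allylic alkylation of the 6-acetyl enol ether of dimedone with (E)-1,3-dichlorobut-2-ene; acetyl ⇒ ethynyl ⇒ 1-chloroethenyl; a Stork–Danheiser methyl transposition gives the ring A enone.
4. Ring order: ring A is bought (dimedone ethyl enol ether); ring B is closed second, in the key step.

Key step: step 6

Remark: (E)-1,3-dichlorobut-2-ene is taken as available as the pure E isomer (otherwise distilled from the commercial E/Z mixture), and the ligand enantiomer of step 2 is chosen to give the (6R)-ketone.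

**Step 1**
Reactants: 1 3-ethoxy-5,5-dimethylcyclohex-2-en-1-one
Product: 2 6-acetyl-3-ethoxy-5,5-dimethylcyclohex-2-en-1-one
Conditions: LiN(i-Pr)2 (1.2 equiv), THF, −78 °C; then MeC(O)N(OMe)Me, −78 → 0 °C; aq. NH4Cl
Reagents that add atoms: N-methoxy-N-methylacetamide, CON(C)C(C)=O
Why: Kinetic α′-deprotonation of the vinylogous ester (Stork–Danheiser regiochemistry) followed by Claisen-type C-acylation with the Weinreb amide should give the β-diketone without O-acylation, because the chelated tetrahedral adduct only collapses on work-up.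

**Step 2**
Reactants: 2 6-acetyl-3-ethoxy-5,5-dimethylcyclohex-2-en-1-one; 3 (2E)-1,3-dichlorobut-2-ene
Product: 4 (6R)-6-acetyl-6-[(2E)-3-chlorobut-2-en-1-yl]-3-ethoxy-5,5-dimethylcyclohex-2-en-1-one
Conditions: Pd2(dba)3·CHCl3 (2.5 mol%), enantiopure DACH-phenyl Trost ligand (7.5 mol%, the form that delivers 4), Cs2CO3, toluene, 0 °C → rt
Reagents that add atoms: none
Why: In this Tsuji–Trost asymmetric allylic alkylation of a prochiral 2-acyl-ketone enolate the allylic chloride ionises to a π-allyl complex that is attacked at its CH2 terminus, so the E chloroalkene is kept, C-allylation wins because O-allylation is reversible under palladium, and the chiral ligand pocket differentiates the enolate faces to set the quaternary carbon as R.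

**Step 3**
Reactants: 4 (6R)-6-acetyl-6-[(2E)-3-chlorobut-2-en-1-yl]-3-ethoxy-5,5-dimethylcyclohex-2-en-1-one
Product: 6 (6R)-6-[(2E)-3-chlorobut-2-en-1-yl]-3-ethoxy-6-ethynyl-5,5-dimethylcyclohex-2-en-1-one, via enol diethyl phosphate 5 (not isolated)
Conditions: LiN(i-Pr)2 (1.1 equiv), THF, −78 °C; ClP(O)(OEt)2; then LiN(i-Pr)2 (2.3 equiv), −78 °C → rt; aq. NH4Cl
Reagents that add atoms: none
Why: The Negishi methyl ketone to alkyne sequence (kinetic enolate, O-phosphorylation, base-induced β-elimination of diethyl phosphate) should act only on the acetyl group, whose hydrogens are the kinetically most accessible, and the alkyne both masks this carbon against MeLi and is the precursor of the terminating chloroalkene.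

**Step 4**
Reactants: 6 (6R)-6-[(2E)-3-chlorobut-2-en-1-yl]-3-ethoxy-6-ethynyl-5,5-dimethylcyclohex-2-en-1-one
Product: 8 (4R)-4-[(2E)-3-chlorobut-2-en-1-yl]-4-ethynyl-3,5,5-trimethylcyclohex-2-en-1-one, via 1,2-adduct carbinol 7 (not isolated)
Conditions: MeLi (3 equiv), THF, −78 → 0 °C; then 1 M aq. HCl, rt
Reagents that add atoms: methyllithium, [Li]C
Why: In this Stork–Danheiser transposition MeLi first deprotonates the alkyne and then adds 1,2 to the vinylogous ester carbonyl, and acid hydrolysis of the enol ether with loss of water should give the 3-methyl enone of ring A without touching the quaternary centre or the chloroalkene.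

**Step 5**
Reactants: 8 (4R)-4-[(2E)-3-chlorobut-2-en-1-yl]-4-ethynyl-3,5,5-trimethylcyclohex-2-en-1-one
Product: 9 (4S)-4-[(2E)-3-chlorobut-2-en-1-yl]-4-(1-chloroethenyl)-3,5,5-trimethylcyclohex-2-en-1-one
Conditions: HCl·DMPU (1.5 equiv), Ph3PAuCl (5 mol%), ClCH2CH2Cl, rt
Reagents that add atoms: hydrogen chloride (as its DMPU complex), Cl
Why: Gold-catalysed Markovnikov hydrochlorination of a terminal alkyne should give the 2-chloro-1-alkene, while the electron-poor enone and the internal chloroalkene are inert (the descriptor changes only because of the priority change).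

**Step 6**
Reactants: 9 (4S)-4-[(2E)-3-chlorobut-2-en-1-yl]-4-(1-chloroethenyl)-3,5,5-trimethylcyclohex-2-en-1-one
Product: 11 (3S,4S,6S)-4-bromo-3-chloro-3,7,11,11-tetramethylspiro[5.5]undec-7-ene-1,9-dione, via chloro hexafluoroisopropyl ether 10 (not isolated)
Conditions: NBS (1.05 equiv), CH2Cl2/(CF3)2CHOH 4:1, −40 → 0 °C, dark; then aq. NaHCO3
Reagents that add atoms: N-bromosuccinimide, O=C1CCC(=O)N1Br; water, O
Why: Proposed new method: Br+ from NBS, activated by hydrogen bonding to (CF3)2CHOH, adds to the CH carbon of the trisubstituted (E)-chloroalkene and gives a bromine-bridged α-chlorocarbenium ion at the chlorine-bearing carbon, which is attacked anti to bromine by the CH2 terminus of the 1-chloroethenyl group; the new α-chlorocarbenium ion at the future C-1 is trapped by the fluorinated alcohol and the geminal chloro ether is hydrolysed to the ketone on work-up, so that the first C–Cl bond survives as the tertiary chloride and the second is only a latent carbonyl. The closest known reaction types are the bromonium-initiated cation–olefin (polyene) cyclisation and the Lansbury chloro-olefin annulation, in which a 2-chloroalkene terminates a cationic cyclisation and is hydrolysed to a ketone; what is new is a vinyl chloride as the initiating olefin, whose mesomerically stabilised α-chloro cation forms the C–C bond at the halogenated carbon. Ring B closes in the 6-endo mode with respect to the terminating olefin (both of its carbons enter the ring) through a chair-like transition state. C-4 and C-3 are set relative to each other by the stereospecific anti addition of Br and carbon across the E double bond (Br and Cl trans and both equatorial, the C-3 methyl axial), and relative to the spiro carbon by the chair that keeps bromine and the bulky CMe2 arm of ring A equatorial and puts the flat C(Me)=CH arm axial. The step needs Br+ to choose the trisubstituted chloroalkene and its two faces to be sorted: the 1,1-disubstituted chloroalkene on the neopentylic carbon is less nucleophilic and more hindered, the enone double bond is electron-poor, no enol ether, allylsilane or electron-rich olefin is present, and bromonium formation on a deactivated olefin that is captured only by a weak π-nucleophile should be reversible, so that the chair preference is expressed under Curtin–Hammett control.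

**Step 7**
Reactants: 11 (3S,4S,6S)-4-bromo-3-chloro-3,7,11,11-tetramethylspiro[5.5]undec-7-ene-1,9-dione
Product: 12 (6S,7S,9S,10S)-10-bromo-9-chloro-7-hydroxy-1,5,5,9-tetramethylspiro[5.5]undec-1-en-3-one
Conditions: NaBH4 (1 equiv), MeOH/CH2Cl2 1:1, −78 → −20 °C
Reagents that add atoms: none
Why: Borohydride reduction at low temperature should take the saturated ring B ketone before the β,β-disubstituted ring A enone and removes the base-sensitive β-chloro ketone at once, and the new carbinol is set by equatorial hydride attack because the axial methyl on the β-carbon blocks the axial trajectory, which gives the axial (S) alcohol cis to that methyl.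

**Step 8**
Reactants: 12 (6S,7S,9S,10S)-10-bromo-9-chloro-7-hydroxy-1,5,5,9-tetramethylspiro[5.5]undec-1-en-3-one
Product: 14 (6R,7S,9S,10S)-4,10-dibromo-9-chloro-1,5,5,9-tetramethyl-7-[(trimethylsilyl)oxy]spiro[5.5]undec-1-en-3-one (both C-4 epimers), via bis-silyl dienol ether 13 (not isolated)
Conditions: LiN(i-Pr)2 (2.3 equiv), Me3SiCl (3 equiv), THF, −78 °C; then NBS (1.05 equiv), THF, −78 °C
Reagents that add atoms: chlorotrimethylsilane, C[Si](C)(C)Cl; N-bromosuccinimide, O=C1CCC(=O)N1Br
Why: Kinetic α′-deprotonation of the enone with in situ silylation gives the cross-conjugated silyl dienol ether and the silyl ether of the carbinol, and electrophilic bromination of the dienol ether then places bromine on the carbon next to the gem-dimethyl group, whose configuration is irrelevant because it becomes sp2 in step 10 (the spiro descriptor changes only through priorities).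

**Step 9**
Reactants: 14 (6R,7S,9S,10S)-4,10-dibromo-9-chloro-1,5,5,9-tetramethyl-7-[(trimethylsilyl)oxy]spiro[5.5]undec-1-en-3-one
Product: 15 (6R,7S,9S,10S)-4,10-dibromo-9-chloro-1,5,5,9-tetramethyl-7-[(trimethylsilyl)oxy]spiro[5.5]undec-1-en-3-ol (3,4-cis)
Conditions: i-Bu2AlH (2.2 equiv), CH2Cl2, −78 °C; aq. potassium sodium tartrate
Reagents that add atoms: none
Why: The 1,2-reduction of the α-bromo enone by the non-basic aluminium hydride should deliver hydride anti to the C–Br bond (Felkin–Anh control) and give the cis bromohydrin, in which the hydrogen geminal to bromine is trans to the new oxygen as the next step requires.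

**Step 10**
Reactants: 15 (6R,7S,9S,10S)-4,10-dibromo-9-chloro-1,5,5,9-tetramethyl-7-[(trimethylsilyl)oxy]spiro[5.5]undec-1-en-3-ol
Product: 17 (1S,3S,4S,6R)-4,10-dibromo-3-chloro-3,7,11,11-tetramethylspiro[5.5]undeca-7,9-dien-1-ol, via trimethylsilyl ether 16 (not isolated)
Conditions: Ph2S[OC(CF3)2Ph]2 (Martin sulfurane, 1.5 equiv), CH2Cl2, 0 °C → rt; then citric acid, MeOH, 0 °C
Reagents that add atoms: none
Why: Martin sulfurane dehydration of the unhindered allylic alcohol should proceed by anti elimination of the hydrogen geminal to bromine (the only sp3 β-hydrogen, acidified by Br) to give the conjugated 2-bromo-1,3-diene, while the silyl ether keeps the C-1 oxygen from reacting with the sulfurane or capturing an allylic cation and is then removed by mild acidic methanolysis.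

**Compound list**

1 | 3-ethoxy-5,5-dimethylcyclohex-2-en-1-one | CCOC1=CC(=O)CC(C)(C)C1 | starting material
2 | 6-acetyl-3-ethoxy-5,5-dimethylcyclohex-2-en-1-one (racemic, enolisable C-6) | CCOC1=CC(=O)C(C(C)=O)C(C)(C)C1 | intermediate
3 | (2E)-1,3-dichlorobut-2-ene | ClC/C=C(/Cl)C | starting material
4 | (6R)-6-acetyl-6-[(2E)-3-chlorobut-2-en-1-yl]-3-ethoxy-5,5-dimethylcyclohex-2-en-1-one | CCOC1=CC(=O)[C@](C(C)=O)(C/C=C(/Cl)C)C(C)(C)C1 | intermediate
5 | diethyl 1-[(1R)-1-[(2E)-3-chlorobut-2-en-1-yl]-4-ethoxy-6,6-dimethyl-2-oxocyclohex-3-en-1-yl]ethenyl phosphate | CCOC1=CC(=O)[C@](C(=C)OP(=O)(OCC)OCC)(C/C=C(/Cl)C)C(C)(C)C1 | intermediate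
6 | (6R)-6-[(2E)-3-chlorobut-2-en-1-yl]-3-ethoxy-6-ethynyl-5,5-dimethylcyclohex-2-en-1-one | CCOC1=CC(=O)[C@](C#C)(C/C=C(/Cl)C)C(C)(C)C1 | intermediate
7 | (6R)-6-[(2E)-3-chlorobut-2-en-1-yl]-3-ethoxy-6-ethynyl-1,5,5-trimethylcyclohex-2-en-1-ol (C-1 epimers, formed as the lithium alkoxide) | CCOC1=CC(C)(O)[C@](C#C)(C/C=C(/Cl)C)C(C)(C)C1 | intermediate
8 | (4R)-4-[(2E)-3-chlorobut-2-en-1-yl]-4-ethynyl-3,5,5-trimethylcyclohex-2-en-1-one | CC1=CC(=O)CC(C)(C)[C@@]1(C#C)C/C=C(/Cl)C | intermediate
9 | (4S)-4-[(2E)-3-chlorobut-2-en-1-yl]-4-(1-chloroethenyl)-3,5,5-trimethylcyclohex-2-en-1-one | CC1=CC(=O)CC(C)(C)[C@@]1(C(Cl)=C)C/C=C(/Cl)C | intermediate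
10 | (6S,9S,10S)-10-bromo-7,9-dichloro-7-[(1,1,1,3,3,3-hexafluoropropan-2-yl)oxy]-1,5,5,9-tetramethylspiro[5.5]undec-1-en-3-one (C-7 unassigned) | CC1=CC(=O)CC(C)(C)[C@@]12C[C@H](Br)[C@@](C)(Cl)CC2(Cl)OC(C(F)(F)F)C(F)(F)F | intermediate
11 | (3S,4S,6S)-4-bromo-3-chloro-3,7,11,11-tetramethylspiro[5.5]undec-7-ene-1,9-dione | CC1=CC(=O)CC(C)(C)[C@@]12C[C@H](Br)[C@@](C)(Cl)CC2=O | intermediate
12 | (6S,7S,9S,10S)-10-bromo-9-chloro-7-hydroxy-1,5,5,9-tetramethylspiro[5.5]undec-1-en-3-one | CC1=CC(=O)CC(C)(C)[C@@]12C[C@H](Br)[C@@](C)(Cl)C[C@@H]2O | intermediate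
13 | (6R,7S,9S,10S)-10-bromo-9-chloro-1,5,5,9-tetramethyl-3,7-bis[(trimethylsilyl)oxy]spiro[5.5]undeca-1,3-diene | CC1=CC(O[Si](C)(C)C)=CC(C)(C)[C@@]12C[C@H](Br)[C@@](C)(Cl)C[C@@H]2O[Si](C)(C)C | intermediate
14 | (6R,7S,9S,10S)-4,10-dibromo-9-chloro-1,5,5,9-tetramethyl-7-[(trimethylsilyl)oxy]spiro[5.5]undec-1-en-3-one (both C-4 epimers) | CC1=CC(=O)C(Br)C(C)(C)[C@@]12C[C@H](Br)[C@@](C)(Cl)C[C@@H]2O[Si](C)(C)C | intermediate
15 | (6R,7S,9S,10S)-4,10-dibromo-9-chloro-1,5,5,9-tetramethyl-7-[(trimethylsilyl)oxy]spiro[5.5]undec-1-en-3-ol (3,4-cis, C-3/C-4 not fixed relative to C-6) | CC1=CC(O)C(Br)C(C)(C)[C@@]12C[C@H](Br)[C@@](C)(Cl)C[C@@H]2O[Si](C)(C)C | intermediate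
16 | {[(1S,3S,4S,6R)-4,10-dibromo-3-chloro-3,7,11,11-tetramethylspiro[5.5]undeca-7,9-dien-1-yl]oxy}trimethylsilane | CC1=CC=C(Br)C(C)(C)[C@@]12C[C@H](Br)[C@@](C)(Cl)C[C@@H]2O[Si](C)(C)C | intermediate
17 | (1S,3S,4S,6R)-4,10-dibromo-3-chloro-3,7,11,11-tetramethylspiro[5.5]undeca-7,9-dien-1-ol | CC1=CC=C(Br)C(C)(C)[C@@]12C[C@H](Br)[C@@](C)(Cl)C[C@@H]2O | target

**Step count and risks**

Total step count: 10. Longest linear sequence: 10 steps (from compound 1).

Steps most likely to fail:

1. Step 6 (proposed new method). What may go wrong: attack of Br+ on the terminating chloroalkene, capture of the first cation by solvent or proton loss to an allylic bromide before the C–C bond forms, a 1,2-shift at the second cation, or poor facial selectivity relative to the spiro carbon.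

2. Step 10. What may go wrong: elimination through the allylic cation toward the ring methyl group (exocyclic diene) instead of toward the bromine-bearing carbon, or loss of the silyl ether followed by capture of the cation by the C-1 oxygen. The fallback sets out from compound 14 and comes back at compound 16, so that no cation and no regiochemical choice are involved.
   - Deprotonation of the α-bromo ketone at the bromine-bearing carbon and O-triflation (KN(SiMe3)2, PhNTf2, THF, −78 °C) should give the enol triflate (6R,7S,9S,10S)-4,10-dibromo-9-chloro-1,5,5,9-tetramethyl-7-[(trimethylsilyl)oxy]spiro[5.5]undeca-1,3-dien-3-yl trifluoromethanesulfonate F1.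
   - Palladium-catalysed hydrogenolysis of the C–OTf bond (Pd(OAc)2, 1,3-bis(diphenylphosphino)propane, HCO2H/Et3N, DMF, 60 °C; the bidentate phosphine favours the triflate over the vinyl bromide) should give silyl ether 16, which is desilylated as in step 10.

3. Step 2. What may go wrong: sluggish C-allylation at the carbon flanked by the gem-dimethyl group, low enantioselectivity, or erosion of the E geometry by π–σ–π isomerisation of the allyl complex. The fallback sets out from compounds 2 and 3 and comes back at compound 4.
   - The enolate is alkylated directly (SN2, no π-allyl intermediate, so the olefin geometry cannot change) under chiral phase-transfer catalysis: a C2-symmetric N-spiro binaphthyl quaternary ammonium bromide (1 mol%), CsOH·H2O, toluene, −40 °C.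
   - No compound outside the list is made (F0).

**Further compounds**

F1 | step 10 | (6R,7S,9S,10S)-4,10-dibromo-9-chloro-1,5,5,9-tetramethyl-7-[(trimethylsilyl)oxy]spiro[5.5]undeca-1,3-dien-3-yl trifluoromethanesulfonate | CC1=CC(OS(=O)(=O)C(F)(F)F)=C(Br)C(C)(C)[C@@]12C[C@H](Br)[C@@](C)(Cl)C[C@@H]2O[Si](C)(C)C
F0 | step 2 | none | none
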